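**Assumption:** (R)-(–)-linalool (1) is the cheap chiral material and supplies C4 and C12 (cembrane numbering). C7, C8, C11, C1 and C3 are set by substrate control. Where a minor diastereomer forms, it is separated.

## Retrosynthetic overview
1. Target ⇐ C3 ketone (chelation-controlled reduction last) ⇐ bridged α-methylene ε-lactone, made by lactonising the C17 acid onto the tertiary C12-OH.
2. The 14-membered carbocycle ⇐ C1–C2 bond, formed by a photoredox/cobaloxime dehydrogenative radical macrocyclisation of a C3 silyl enol ether onto the prenyl-type alkene. This sets C1 and the exocyclic methylene.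
3. The open chain ⇐ two (R)-linalool halves, joined at C9–C10 by opening the C8/C9 epoxide with a hydrazone aza-enolate. The THF (C4–O–C7, C8-OH) comes from epoxidation and acid cyclisation of 8-hydroxylinalool, and C11-OH from a Felkin reduction.
4. Ring order: THF, then the C9–C10 chain, then the 14-membered carbocycle, then the 7-membered lactone.

## Route

**Step 1**
Reactants: 1 (R)-(–)-linalool
Product: 2 (3R,6E)-3,7-dimethylocta-1,6-diene-3,8-diol
Conditions: SeO2 (5 mol%), TBHP, CH2Cl2, 0 °C → rt
Reagents that add atoms: tert-butyl hydroperoxide, CC(C)(C)OO (source of the new OH oxygen)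
Why: Riley allylic oxidation hydroxylates the methyl trans to the chain of the prenyl unit, giving the E-allylic alcohol (this becomes C17). The C4 carbinol is untouched.

**Step 2**
Reactants: 2
Product: 3 (2R)-2-[(2S,5R)-5-ethenyl-5-methyloxolan-2-yl]propane-1,2-diol (cis-THF)
Conditions: VO(acac)2 (2 mol%), TBHP, CH2Cl2, 0 °C; then CSA (10 mol%), rt; separate cis/trans THF by chromatography
Reagents that add atoms: tert-butyl hydroperoxide, CC(C)(C)OO
Why: The C9-OH directs epoxidation of the C7=C8 alkene, which gives both faces with no control. The C4 tertiary OH then opens the epoxide in a 5-exo fashion at C7 with inversion. The two epoxide faces therefore give cis-(4R,7S,8R) and trans-(4R,7R,8S) THFs. The CH2OH on C8 disfavours the tertiary 6-endo pathway. The cis isomer (the target's 7S,8R) is isolated, in roughly 35–40% yield.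

**Step 3**
Reactants: 3
Product: 4 (2R)-2-[(2S,5R)-5-ethenyl-5-methyloxolan-2-yl]-2-methyloxirane
Conditions: TsCl, Et3N, DMAP, CH2Cl2, 0 °C; then t-BuOK, THF, 0 °C
Reagents that add atoms: none
Why: The primary OH is tosylated selectively. The tertiary alkoxide then closes the epoxide by 3-exo-tet displacement without touching C8, so C8 is retained.

**Step 4**
Reactants: 2
Product: 5 (3R,6E)-8-(TBS-oxy)-3,7-dimethylocta-1,6-dien-3-ol
Conditions: TBSCl, imidazole, CH2Cl2, 0 °C
Reagents that add atoms: tert-butyldimethylsilyl chloride, CC(C)(C)[Si](C)(C)Cl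
Why: Silylation is selective for the primary OH; the tertiary C12 carbinol stays free and keeps its configuration.

**Step 5**
Reactants: 5
Product: 6 (3R,6E)-8-(TBS-oxy)-3-hydroxy-3,7-dimethyloct-6-en-2-one
Conditions: PdCl2 (10 mol%), CuCl (1 equiv), O2 (1 atm), DMF/H2O 7:1, 25 °C
Reagents that add atoms: water, O (ketone oxygen)
Why: Wacker oxidation is selective for the terminal vinyl group over the trisubstituted alkene, and Markovnikov selectivity is reinforced by the adjacent OH. This gives the C11 methyl ketone; C12 is untouched.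

**Step 6**
Reactants: 6
Product: 7 N,N-dimethylhydrazone of 6
Conditions: Me2NNH2 (3 equiv), AcOH (cat.), EtOH, 4 Å MS, 60 °C
Reagents that add atoms: 1,1-dimethylhydrazine, CN(C)N
Why: The hydrazone makes the ketone a regiospecific nucleophile at C10, the only enolisable carbon because C12 is quaternary.

**Step 7**
Reactants: 4 and 7
Product: 8 the C9–C10-coupled hydrazone
Conditions: LDA (2.2 equiv), THF, –78 → 0 °C; then 4, 0 → 25 °C
Reagents that add atoms: none
Why: The lithium aza-enolate opens the 2,2-disubstituted epoxide at its unhindered CH2 (C9) by SN2. This forms C9–C10 and regenerates the C8 tertiary alcohol with retention.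

**Step 8**
Reactants: 8
Product: 9 the C11 ketone
Conditions: CuCl2·2H2O (3 equiv), THF/pH 7 buffer 1:1, 25 °C
Reagents that add atoms: water, O
Why: Oxidative hydrolysis of the hydrazone leaves the alkenes and silyl ether intact.

**Step 9**
Reactants: 9
Product: 10 the (11R)-alcohol (syn 11,12-diol)
Conditions: a) TMSOTf, 2,6-lutidine, CH2Cl2, –78 °C; b) L-Selectride, THF, –78 °C; c) K2CO3, MeOH, 0 °C
Reagents that add atoms: none (TMS is removed again)
Why: The α-OTMS ketone is reduced under non-chelating Felkin–Anh control. The OTMS group sits perpendicular to the carbonyl and hydride attacks anti to it, past the C12 methyl, giving 11R.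

**Step 10**
Reactants: 10
Product: 11 the C3 methyl ketone
Conditions: PdCl2 (10 mol%), CuCl (1 equiv), O2, DMF/H2O 7:1, 25 °C
Reagents that add atoms: water, O
Why: Chemoselective Wacker oxidation of the vinyl group on the quaternary THF carbon; C4 is not touched.

**Step 11**
Reactants: 11
Product: 12 the per-silylated enol ether (enol-OTMS and OTMS at C8, C11, C12; C17 stays OTBS)
Conditions: TMSOTf (6 equiv), Et3N (10 equiv), CH2Cl2, 0 °C
Reagents that add atoms: trimethylsilyl triflate, C[Si](C)(C)OS(=O)(=O)C(F)(F)F
Why: The only enolisable position is the methyl (C2), so a single terminal enol silane forms, and the three free OH groups are masked transiently.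

**Step 12**
Reactants: 12
Product: 13 the macrocyclic C3 ketone, tetrasilylated (three OTMS and one OTBS), used crude
Conditions: [Ir(dF(CF3)ppy)2(dtbbpy)]PF6 (2 mol%), Co(dmgH)2pyCl (10 mol%), 2,6-lutidine (0.2 equiv), MeCN/MeOH 20:1 (1 mM, syringe-pump addition), 450 nm LEDs, 25 °C, N2
Reagents that add atoms: none (MeOH removes the TMS as TMSOMe; H2 is evolved)
Why: Proposed new method: photo-oxidation of the enol silane (about +1.0 V, well below the alkene) and desilylation give an electrophilic α-keto radical at C2. This radical adds to the less substituted C1 of the electron-rich prenyl-type alkene, which closes the 14-membered ring and leaves a tertiary radical at C15. Co(II) then abstracts a methyl hydrogen to give the 1,1-disubstituted C15=C16 alkene, and H2 release closes the cycle. The closest known reaction types are photoredox/cobaloxime dehydrogenative radical-Heck coupling and α-carbonyl radical additions to alkenes. C1 is set in the macrocyclic transition state by C12 and the cis-THF. The wrong C1 epimer cannot form the 1,12-lactone bridge in step 15, so it is removed there.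

**Step 13**
Reactants: 13
Product: 14 the macrocyclic tetraol ketone
Conditions: TBAF (8 equiv), THF, 25 °C
Reagents that add atoms: none
Why: Fluoride removes all TMS and TBS groups. The 14-membered ring is already closed and every stereocentre is quaternary or non-epimerisable.

**Step 14**
Reactants: 14
Product: 15 the C17 acid (α-methylene seco-acid)
Conditions: TEMPO (20 mol%), PhI(OAc)2 (3 equiv), MeCN/H2O 1:1, 25 °C
Reagents that add atoms: water, O
Why: The primary allylic alcohol is oxidised selectively (through the aldehyde) to the acrylic acid; the hindered secondary and the tertiary OH groups are spared.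

**Step 15**
Reactants: 15
Product: 16 the bridged α-methylene ε-lactone with the C3 ketone
Conditions: 2,4,6-Cl3C6H2COCl, Et3N, THF, 25 °C; then slow addition to DMAP (10 equiv), toluene, 80 °C, 2 mM
Reagents that add atoms: none
Why: Yamaguchi lactonisation closes the 7-membered ring onto the tertiary C12-OH with retention. The C3 carbonyl prevents competing δ-lactone formation from C3-OH.

**Step 16**
Reactants: 16
Product: 17 Querciformolide D
Conditions: Zn(BH4)2, Et2O/THF, –40 °C
Reagents that add atoms: none
Why: Zn(BH4)2 chelates the C3 carbonyl and the THF oxygen, and hydride enters from the methyl side (Cram-chelate), giving 3S. The α-methylene lactone is untouched.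

## Compound list
1 | (R)-(–)-linalool | C=C[C@](C)(O)CCC=C(C)C | starting material
2 | (3R,6E)-3,7-dimethylocta-1,6-diene-3,8-diol | C=C[C@](C)(O)CC/C=C(\C)CO | intermediate
3 | (2R)-2-[(2S,5R)-5-ethenyl-5-methyloxolan-2-yl]propane-1,2-diol | C=C[C@@]1(C)CC[C@H](O1)[C@](C)(O)CO | intermediate
4 | (2R)-2-[(2S,5R)-5-ethenyl-5-methyloxolan-2-yl]-2-methyloxirane | C=C[C@@]1(C)CC[C@H](O1)[C@@]2(C)CO2 | intermediate
5 | (3R,6E)-8-(TBS-oxy)-3,7-dimethylocta-1,6-dien-3-ol | C=C[C@](C)(O)CC/C=C(\C)CO[Si](C)(C)C(C)(C)C | intermediate
6 | (3R,6E)-8-(TBS-oxy)-3-hydroxy-3,7-dimethyloct-6-en-2-one | CC(=O)[C@](C)(O)CC/C=C(\C)CO[Si](C)(C)C(C)(C)C | intermediate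
7 | N,N-dimethylhydrazone of 6 | CC(=NN(C)C)[C@](C)(O)CC/C=C(\C)CO[Si](C)(C)C(C)(C)C | intermediate
8 | C9–C10-coupled hydrazone (THF, C8-OH, C12-OH, prenyl-OTBS) | C=C[C@@]1(C)CC[C@H](O1)[C@](C)(O)CCC(=NN(C)C)[C@](C)(O)CC/C=C(\C)CO[Si](C)(C)C(C)(C)C | intermediate
9 | C11 ketone | C=C[C@@]1(C)CC[C@H](O1)[C@](C)(O)CCC(=O)[C@](C)(O)CC/C=C(\C)CO[Si](C)(C)C(C)(C)C | intermediate
10 | (11R)-alcohol (syn 11,12-diol) | C=C[C@@]1(C)CC[C@H](O1)[C@](C)(O)CC[C@@H](O)[C@](C)(O)CC/C=C(\C)CO[Si](C)(C)C(C)(C)C | intermediate
11 | C3 methyl ketone | CC(=O)[C@@]1(C)CC[C@H](O1)[C@](C)(O)CC[C@@H](O)[C@](C)(O)CC/C=C(\C)CO[Si](C)(C)C(C)(C)C | intermediate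
12 | per-silylated enol ether | C=C(O[Si](C)(C)C)[C@@]1(C)CC[C@H](O1)[C@](C)(O[Si](C)(C)C)CC[C@@H](O[Si](C)(C)C)[C@](C)(O[Si](C)(C)C)CC/C=C(\C)CO[Si](C)(C)C(C)(C)C | intermediate
13 | macrocyclic C3 ketone, tetrasilylated | C=C(CO[Si](C)(C)C(C)(C)C)[C@H]1CC(=O)[C@@]2(C)CC[C@H](O2)[C@](C)(O[Si](C)(C)C)CC[C@@H](O[Si](C)(C)C)[C@](C)(O[Si](C)(C)C)CC1 | intermediate
14 | macrocyclic tetraol ketone | C=C(CO)[C@H]1CC(=O)[C@@]2(C)CC[C@H](O2)[C@](C)(O)CC[C@@H](O)[C@](C)(O)CC1 | intermediate
15 | seco-acid (α-methylene acrylic acid) | C=C(C(=O)O)[C@H]1CC(=O)[C@@]2(C)CC[C@H](O2)[C@](C)(O)CC[C@@H](O)[C@](C)(O)CC1 | intermediate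
16 | bridged lactone, C3 ketone | C=C1C(=O)O[C@]2(C)CC[C@@H]1CC(=O)[C@@]1(C)CC[C@H](O1)[C@](C)(O)CC[C@H]2O | intermediate
17 | Querciformolide D | C=C1C(=O)O[C@]2(C)CC[C@@H]1C[C@H](O)[C@@]1(C)CC[C@H](O1)[C@](C)(O)CC[C@H]2O | target

## Totals
Total steps: 16. Longest linear sequence: 14 (1 → 2 → 5 → 6 → 7 → 8 → 9 → 10 → 11 → 12 → 13 → 14 → 15 → 16 → 17).

## Three steps most likely to fail
1. **Step 12 (proposed new method).** The electrophilic α-keto radical may undergo 1,5-HAT from the α-oxy C7–H, the regiochemistry of Co-mediated desaturation (methyl versus CH2OTBS) may be poor, and the C1 diastereoselectivity is uncertain. Fallback: change the bond-forming mode to a known photoredox decarboxylative Giese macrocyclisation. Use a C2 N-hydroxyphthalimide ester (β-OH acid) and a C1 (Z)-2-(phenylsulfonylmethyl)enoate acceptor, where β-scission of PhSO2• forms the methylene.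
2. **Step 15.** Lactonisation of a tertiary alcohol in competition with the C11-OH may give oligomers or the 8-membered lactone. Fallback: skip the acid and oxidise diol 14 directly to 16 through the 7-membered lactol (TEMPO/PhI(OAc)2 or Ru-catalysed dehydrogenative lactonisation).
3. **Step 16.** Chelation control may give the wrong C3 epimer in the rigid bicycle. Fallback: invert the 3R alcohol by Mitsunobu esterification (p-nitrobenzoic acid, DIAD, PPh3) followed by methanolysis.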